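**Retrosynthetic overview**
1. Target 13 ⇐ 12: one hydride operation turns the C2 imide and the C3 ester into the two CH2OH groups and releases the auxiliary.
2. 12 ⇐ 10: the only ring is closed at C1–C8a. The veratryl CH2 of an 8–8′-linked benzyl/benzylidene succinate is oxidised to a quinone-methide-type cation, which the trimethoxycinnamate ring traps as in cyclolignan biogenesis; C1 is set trans to C2.
3. 10 ⇐ 7 + 8: the C2 (C8′) stereocentre comes from an Evans alkylation.
4. 7 ⇐ 4 + 5, and 4 ⇐ 1 + 2 by Stobbe condensation; the (E)-arylidene holds the nucleophilic arene cis to C8′.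
5. Ring order: a single ring-forming event (step 4); no other ring is built.

Assumption: the target is the (1R,2S)-1,2-trans isomer encoded by the SMILES; 3,4-dimethoxybenzyl bromide and both enantiomers of 4-benzyl-2-oxazolidinone are bought (the bromide used fresh).

**Route**

Step 1
Reactants: 1 3,4,5-trimethoxybenzaldehyde; 2 dimethyl succinate
Product: 4 (E)-3-(methoxycarbonyl)-4-(3,4,5-trimethoxyphenyl)but-3-enoic acid, via paraconate lactone 3 (not isolated)
Conditions: NaOMe (2 equiv), MeOH, reflux; then aq. HCl; recrystallise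
Reagents that add atoms: none
Why: Stobbe condensation – aldol addition, lactonisation to the paraconate and E1cB ring opening give the half-ester, with the thermodynamically preferred (E)-alkene (aryl trans to CO2Me, cis to the CH2CO2H arm).

Step 2
Reactants: 4 (E)-3-(methoxycarbonyl)-4-(3,4,5-trimethoxyphenyl)but-3-enoic acid; 5 (S)-4-benzyl-2-oxazolidinone
Product: 7 (S)-4-benzyl-3-[(E)-3-(methoxycarbonyl)-4-(3,4,5-trimethoxyphenyl)but-3-enoyl]oxazolidin-2-one, via mixed pivalic anhydride 6 (not isolated)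
Conditions: PivCl, Et3N, THF, −20 °C; then LiCl, 5, −20 °C → rt
Reagents that add atoms: none
Why: N-acylation of the oxazolidinone through the mixed anhydride (one-pot PivCl/LiCl imide formation) is selective for the free acid over the methyl ester and leaves the conjugated alkene untouched.

Step 3
Reactants: 7 (S)-4-benzyl-3-[(E)-3-(methoxycarbonyl)-4-(3,4,5-trimethoxyphenyl)but-3-enoyl]oxazolidin-2-one; 8 3,4-dimethoxybenzyl bromide
Product: 10 (S)-4-benzyl-3-[(2S,3E)-2-(3,4-dimethoxybenzyl)-3-(methoxycarbonyl)-4-(3,4,5-trimethoxyphenyl)but-3-enoyl]oxazolidin-2-one, via sodium Z-enolate 9 (not isolated)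
Conditions: NaHMDS (1.0 equiv), THF, −78 °C; then 8, −78 → −30 °C
Reagents that add atoms: none
Why: Evans asymmetric alkylation – the chelated (Z)-enolate is benzylated at the α-carbon on the face opposite the auxiliary benzyl group, which gives the (2S) centre that becomes C2 of the target.

Step 4
Reactants: 10 (S)-4-benzyl-3-[(2S,3E)-2-(3,4-dimethoxybenzyl)-3-(methoxycarbonyl)-4-(3,4,5-trimethoxyphenyl)but-3-enoyl]oxazolidin-2-one
Product: 12 methyl (1R,2S)-2-{[(4S)-4-benzyl-2-oxooxazolidin-3-yl]carbonyl}-1-(3,4-dimethoxyphenyl)-6,7,8-trimethoxy-1,2-dihydronaphthalene-3-carboxylate, via benzylic cation 11 (not isolated)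
Conditions: DDQ (1.05 equiv), CH2Cl2/TFA 4:1, 0 °C, monitored closely; quench with aq. ascorbate/NaHCO3
Reagents that add atoms: none
Why: Proposed new method: DDQ removes hydride (or electron/proton/electron) only from the veratryl CH2, the sole electron-rich benzylic C–H, and the resulting p-methoxybenzyl (quinone-methide-type) cation is trapped in a 6-ring intramolecular Friedel–Crafts alkylation by C2 of the trimethoxyphenyl ring held cis by the (E)-alkene; the aryl group ends pseudoaxial (avoiding the peri 8-OMe) anti to the pseudoaxial C2 acyl (avoiding A(1,2) strain with the C3 ester), i.e. 1,2-trans (1R); the closest known reactions are the DDQ/TFA oxidative cyclisation of dibenzylbutyrolactones to aryltetralins and the acid cyclisation of 7′-hydroxy or dibenzylidene succinates to trans-1-aryl-1,2-dihydronaphthalenes.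

Step 5
Reactants: 12 methyl (1R,2S)-2-{[(4S)-4-benzyl-2-oxooxazolidin-3-yl]carbonyl}-1-(3,4-dimethoxyphenyl)-6,7,8-trimethoxy-1,2-dihydronaphthalene-3-carboxylate
Product: 13 [(1R,2S)-1-(3,4-dimethoxyphenyl)-6,7,8-trimethoxy-1,2-dihydronaphthalene-2,3-diyl]dimethanol
Conditions: LiAlH4 (4 equiv), THF, −10 → 0 °C; Fieser work-up
Reagents that add atoms: none
Why: Hydride reduction cleaves the N-acyl oxazolidinone reductively to the primary alcohol and reduces the conjugated ester 1,2 to the allylic alcohol at low temperature, and neither stereocentre is touched because no enolisable carbonyl survives.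

**Compound list**
1 | 3,4,5-trimethoxybenzaldehyde | COc1cc(C=O)cc(OC)c1OC | starting material
2 | dimethyl succinate | COC(=O)CCC(=O)OC | starting material
3 | methyl 5-oxo-2-(3,4,5-trimethoxyphenyl)tetrahydrofuran-3-carboxylate (paraconate lactone, diastereomer mixture) | COC(=O)C1CC(=O)OC1c1cc(OC)c(OC)c(OC)c1 | intermediate
4 | (E)-3-(methoxycarbonyl)-4-(3,4,5-trimethoxyphenyl)but-3-enoic acid | COC(=O)/C(CC(=O)O)=C/c1cc(OC)c(OC)c(OC)c1 | intermediate
5 | (S)-4-benzyl-2-oxazolidinone | O=C1N[C@@H](Cc2ccccc2)CO1 | starting material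
6 | mixed pivalic anhydride of 4 | COC(=O)/C(CC(=O)OC(=O)C(C)(C)C)=C/c1cc(OC)c(OC)c(OC)c1 | intermediate
7 | (S)-4-benzyl-3-[(E)-3-(methoxycarbonyl)-4-(3,4,5-trimethoxyphenyl)but-3-enoyl]oxazolidin-2-one | COC(=O)/C(CC(=O)N1[C@@H](Cc2ccccc2)COC1=O)=C/c1cc(OC)c(OC)c(OC)c1 | intermediate
8 | 3,4-dimethoxybenzyl bromide | COc1ccc(CBr)cc1OC | starting material
9 | sodium (Z)-enolate of 7 | COC(=O)/C(/C=C(\[O-])N1[C@@H](Cc2ccccc2)COC1=O)=C/c1cc(OC)c(OC)c(OC)c1.[Na+] | intermediate
10 | (S)-4-benzyl-3-[(2S,3E)-2-(3,4-dimethoxybenzyl)-3-(methoxycarbonyl)-4-(3,4,5-trimethoxyphenyl)but-3-enoyl]oxazolidin-2-one | COC(=O)/C(=C/c1cc(OC)c(OC)c(OC)c1)[C@H](Cc1ccc(OC)c(OC)c1)C(=O)N1[C@@H](Cc2ccccc2)COC1=O | intermediate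
11 | benzylic (p-methoxybenzyl, quinone-methide-type) cation from 10 | COC(=O)/C(=C/c1cc(OC)c(OC)c(OC)c1)[C@H]([CH+]c1ccc(OC)c(OC)c1)C(=O)N1[C@@H](Cc2ccccc2)COC1=O | intermediate
12 | methyl (1R,2S)-2-{[(4S)-4-benzyl-2-oxooxazolidin-3-yl]carbonyl}-1-(3,4-dimethoxyphenyl)-6,7,8-trimethoxy-1,2-dihydronaphthalene-3-carboxylate (aryl and C2 acyl trans) | COc1ccc([C@@H]2c3c(cc(OC)c(OC)c3OC)C=C(C(=O)OC)[C@H]2C(=O)N2[C@@H](Cc3ccccc3)COC2=O)cc1OC | intermediate
13 | [(1R,2S)-1-(3,4-dimethoxyphenyl)-6,7,8-trimethoxy-1,2-dihydronaphthalene-2,3-diyl]dimethanol | COc1ccc([C@@H]2c3c(cc(OC)c(OC)c3OC)C=C(CO)[C@H]2CO)cc1OC | target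

**Totals**
Total steps: 5. Longest linear sequence: 5 (1/2 → 4 → 7 → 10 → 12 → 13).

**Steps most likely to fail, with fallbacks**

Step 4 (highest risk). DDQ may over-oxidise 12 at the doubly benzylic C1–H to the arylnaphthalene, or cation 11 may lose the allylic C8′ proton to give a diene. The fallback sets out from 4 and comes back at 13. Acid 4 is coupled (PivCl, Et3N, LiCl) with (R)-4-benzyl-2-oxazolidinone to give the enantiomeric-auxiliary imide F1. An Evans syn boron aldol (Bu2BOTf, iPr2NEt, CH2Cl2, −78 → 0 °C) with 3,4-dimethoxybenzaldehyde gives the syn 7′-hydroxy aldol adduct F2. The boron aldol uses the enolate face opposite to the chelated alkylation, which is why the opposite auxiliary gives the same C8′ sense. TFA in CH2Cl2 at 0 °C ionises the benzylic alcohol to the same type of cation without any oxidant and closes the ring to the trans dihydronaphthalene imide ester F3. LiAlH4 as in step 5 then gives 13.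

Step 3. The conjugated enolate may give γ-alkylation, low diastereoselectivity or epimerisation of the acidic product. The fallback sets out from 4 and comes back at 10. The dianion of 4 (LDA 2.2 equiv, THF, −78 °C) is alkylated with 8 at the carbon α to the carboxylate to give the racemic benzylated acid F4. Coupling F4 with 5 (PivCl, Et3N, LiCl) gives 10 together with its (2R)-diastereomer F5, and the two are separated by chromatography or crystallisation, at best 50 % yield.

Step 5. LiAlH4 may open the oxazolidinone ring at the endocyclic carbonyl of this hindered imide, or reduce the cinnamate-type alkene. The fallback sets out from 12 and comes back at 13. The auxiliary is first removed by transesterification (MeOMgBr, MeOH/THF, 0 °C) to the trans dimethyl diester F6; C2 may equilibrate here, but trans is the stable isomer and C1 is fixed. DIBAL-H (CH2Cl2, −78 → 0 °C) then reduces both esters cleanly 1,2 to 13.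

**Further compounds**
F1 | step 4 | (R)-4-benzyl-3-[(E)-3-(methoxycarbonyl)-4-(3,4,5-trimethoxyphenyl)but-3-enoyl]oxazolidin-2-one | COC(=O)/C(CC(=O)N1[C@H](Cc2ccccc2)COC1=O)=C/c1cc(OC)c(OC)c(OC)c1
F2 | step 4 | (R)-4-benzyl-3-[(2R,3E)-2-[(R)-(3,4-dimethoxyphenyl)(hydroxy)methyl]-3-(methoxycarbonyl)-4-(3,4,5-trimethoxyphenyl)but-3-enoyl]oxazolidin-2-one | COC(=O)/C(=C/c1cc(OC)c(OC)c(OC)c1)[C@H]([C@@H](O)c1ccc(OC)c(OC)c1)C(=O)N1[C@H](Cc2ccccc2)COC1=O
F3 | step 4 | methyl (1R,2S)-2-{[(4R)-4-benzyl-2-oxooxazolidin-3-yl]carbonyl}-1-(3,4-dimethoxyphenyl)-6,7,8-trimethoxy-1,2-dihydronaphthalene-3-carboxylate | COc1ccc([C@@H]2c3c(cc(OC)c(OC)c3OC)C=C(C(=O)OC)[C@H]2C(=O)N2[C@H](Cc3ccccc3)COC2=O)cc1OC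
F4 | step 3 | rac-(E)-2-(3,4-dimethoxybenzyl)-3-(methoxycarbonyl)-4-(3,4,5-trimethoxyphenyl)but-3-enoic acid | COC(=O)/C(=C/c1cc(OC)c(OC)c(OC)c1)C(Cc1ccc(OC)c(OC)c1)C(=O)O
F5 | step 3 | (S)-4-benzyl-3-[(2R,3E)-2-(3,4-dimethoxybenzyl)-3-(methoxycarbonyl)-4-(3,4,5-trimethoxyphenyl)but-3-enoyl]oxazolidin-2-one | COC(=O)/C(=C/c1cc(OC)c(OC)c(OC)c1)[C@@H](Cc1ccc(OC)c(OC)c1)C(=O)N1[C@@H](Cc2ccccc2)COC1=O
F6 | step 5 | dimethyl (1R,2S)-1-(3,4-dimethoxyphenyl)-6,7,8-trimethoxy-1,2-dihydronaphthalene-2,3-dicarboxylate | COc1ccc([C@@H]2c3c(cc(OC)c(OC)c3OC)C=C(C(=O)OC)[C@H]2C(=O)OC)cc1OC
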